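## Analysis of the target

The target is a 3,4-dihydro-1H-isochromen-1-one, numbered O2, C3, C4, C4a to C8a, with C9 the CH2O carbon on C3. Its benzene ring A is pentasubstituted: the side chain on C4a, methyl on C5, methoxy on C6, hydrogen on C7, a free hydroxyl on C8 and the lactone carbonyl on C8a. C3 is a hemiketal carbon that carries a hydroxyl and C9, and C9 is acylated by 2,4-dihydroxy-5,6-dimethylbenzoic acid (ring B), whose carbonyl is flanked by two ortho substituents. There are two stereocentres, C4 (S, benzylic, methyl-bearing) and C3 (R). C3 equilibrates through the open 2-(3-oxobutan-2-yl)benzoic acid, so only C4 has to be set by synthesis. The (3R) lactol is the one expected at equilibrium: the C4 methyl is pushed pseudoaxial by the peri methyl on C5, and the anomeric hydroxyl sits axial and trans to it, with C9 equatorial. The sensitive points are this open form, in which C4–H is benzylic and α to a ketone (epimerisation there is racemisation), dehydration of the lactol across C3–C4, two esters and three free phenols. The hard part is ring A: five contiguous substituents, two oxygens that must end up differentiated, and a stereocentre attached at the most crowded position next to the C5 methyl. The plan rests on one feature: C5–C6–C7–C8 is a four-carbon unit oxygenated at C6 and C8 with a methyl on its C5 end, while C4a and C8a carry the chain and a carboxyl, which is the imprint of an oxygenated diene added across an alkynoate C4a≡C8a.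

## Retrosynthetic reasoning

The two phenols of ring B are masked as benzyl ethers until the end, so target 28 comes from lactol 27 by cleaving two O–benzyl bonds. This is done last because a free resorcinol would not survive the oxidation and the organometallic steps, and the cleavage is neutral, so the lactol and C4 are not disturbed.

Lactol 27 is the ring-closed form of keto acid 26, so the O2–C3 bond is cut. The carboxyl of 26 is carried as the tert-butyl ester 25, whose bulk keeps it from reacting with the C3 oxygen before the ketone is in place. The forward step only has to free the acid; the ring and the C3 configuration then follow from the equilibrium.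

The C3 ketone of 25 is taken back to the alcohol 24 and its silyl ether 23. C4 must not stand next to a carbonyl while ring A is being built, and a silyl ether at C3 also prevents migration of the ring B acyl group from O9 to O3.

Ring A of 23 is cut at C5–C4a and C8–C8a, which gives ynoate 15 and diene 20. These two bonds are chosen because the crowded C4a–C4 bond then already exists in the dienophile. C6–OMe and C8–OH also come out differentiated from the diene, so no selective alkylation of a resorcinol is needed, and C4 is propargylic and not enolisable during the ring formation. The forward reaction has to deliver one regiochemistry and aromatise.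

Ynoate 15 is cut at the C8a–carboxyl bond, back to terminal alkyne 13 and, by removing the silyl group, to alcohol 12. The carboxylation comes late, so the base-sensitive ynoate is carried through only one step.

Alcohol 12 is cut at C3–C4 into aldehyde 8 and mesylate 10, through allenylzinc 11. This one bond formation sets C4 from the chiral-pool alcohol 9 and places the C3 oxygen anti to the methyl. The C3 configuration is lost later, but a single diastereomer keeps the intermediates clean.

Aldehyde 8 already carries ring B. Its C9–O bond is traced to acid 5 through allyl ester 6, because alkylation of the carboxylate avoids attack at the hindered carbonyl. Acid 5 goes back through aldehydes 4 and 3 to resorcinol 1 by formylation at the position between hydroxyl and methyl.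

Diene 20 is the silyl ketene acetal of the vinylogous ester 18, which is the enol ether of keto ester 16.

## Alternatives that were turned down

Alternative 1: The cut is made in ring B and at the ester oxygen, at the C9–O acyl bond and the C1′–C6′ bond of the resorcylate.
- Forward step: the allylic alcohol A1 (ring A complete, C3 still an exocyclic methylene) traps the acylketene released on heating the diketo-dioxinone A2. The triketo ester so formed is cyclised by a carbonate base and aromatised by acid to the free resorcylate A3.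
- For it: the hindered ester is made without acylating with a doubly ortho-substituted benzoic acid, ring B needs no protecting groups, and the sequence follows the biosynthetic logic. On protecting-group economy for ring B it is stronger than the chosen route.
- Against it: ring B is the simple part of the target. In the chosen route it costs three routine steps from 1, and the ester is made by carboxylate alkylation (step 4), which is indifferent to the ortho substituents. The real problems (the pentasubstituted ring A, C4 and the lactol) all sit in A1 and are untouched by this key step. A2 needs a 2-methyl-1,3-diketone terminus to place the two ring B methyls. After A3 the C3 methylene must still be cleaved oxidatively next to a free, electron-rich resorcinol, and the benzyl groups cannot be removed first without hydrogenating that alkene.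
- Comparison: the chosen strategy spends its key step on the difficult ring and reaches the C3 ketone by a plain alcohol oxidation.

Alternative 2: The lactol ring is traced back to a five-membered carbocycle by cutting C1–O2 and O2–C3 and joining C1 to C3, which gives the 2-hydroxyindan-1-one A4.
- Forward step: a periodate reagent cleaves the bond between the ketone carbon and the tertiary carbinol carbon of A4. The carboxylic acid and ketone so formed are held ortho to each other and close to the lactol A5, the tribenzyl ether of the target.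
- For it: the labile keto acid appears only one step before the end, under mild oxidative conditions. Until then C4 is the β-carbon of a rigid indanone and cannot epimerise, and the configuration of the carbinol carbon is irrelevant. On the handling of C4 and of the lactol this alternative is stronger than the chosen route, in which C4 is α to an open-chain ketone in 25.
- Against it: A4 must already carry the complete ring A pattern, so the oxygen differentiation and the five contiguous substituents have to be solved separately. A4 then needs a long linear build-up: ring closure next to the C5 methyl, asymmetric introduction of the C4 methyl, hydroxymethylation and hydroxylation at the carbon between two substituted centres, and acylation of a neopentyl-type alcohol with the hindered acid.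
- Comparison: the chosen strategy is convergent. It assembles ring A with all substituents and the differentiated oxygens in one step from two fragments and takes C4 from a chiral-pool alcohol.

Alternative 3: Ring A is cut at C8a–C4a, as in the polyketide folding.
- Forward step: in the keto-dioxinone A6, C4a is a ketone. An amine base brings the dioxinone carbon C8a onto it in an intramolecular aldol addition, and mild acid dehydrates the aldol to the benzodioxinone A7, with C8–O and the carboxyl tied up as the acetonide and C6–OH free.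
- For it: the ring closure is intramolecular and runs at room temperature, so the crowding at C4a that threatens step 12 matters less. On this point the alternative is stronger. C8–OH and the carboxyl also emerge protected together.
- Against it: in A6 the stereocentre C4 is α to the C4a ketone of a 1,3-dicarbonyl system and β to the silyloxy group on C3, so the amine base can epimerise it or eliminate the silyloxy group. A6 has to be assembled by acylation with an α-chiral acyl donor, a second point of epimerisation risk. The C5 methyl makes the diketone branched, the free C6 hydroxyl needs a separate methylation, and the acetonide must later be opened to reach the lactol.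
- Comparison: in the chosen strategy C4 is propargylic and not enolisable while the ring is formed, and C6–OMe and C8–OH are delivered differentiated.

Key step: step 12

Assumption: the hemiketal carbon C3 equilibrates through the open keto acid, and the (3R) lactol of the target is taken to be the more stable epimer (hydroxyl axial, trans to the pseudoaxial C4 methyl).

## Route

Step 1
Reactants: 1 4,5-dimethylbenzene-1,3-diol
Product: 3 2,4-dihydroxy-5,6-dimethylbenzaldehyde, via aryl iminium chloride 2 (not isolated)
Conditions: POCl3, DMF, MeCN, 0 °C → rt; then H2O, 50 °C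
Reagents that add atoms: N,N-dimethylformamide, CN(C)C=O; water, O
Why: Vilsmeier–Haack formylation; the chloroiminium ion should attack the carbon of 1 that is para to one hydroxyl and ortho to the other (between OH and CH3), as in resorcinol and orcinol, and not the site between the two hydroxyls. Hydrolysis of 2 gives the aldehyde.

Step 2
Reactants: 3 2,4-dihydroxy-5,6-dimethylbenzaldehyde
Product: 4 2,4-bis(benzyloxy)-5,6-dimethylbenzaldehyde
Conditions: BnBr, K2CO3, DMF, 60 °C
Reagents that add atoms: benzyl bromide, BrCc1ccccc1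
Why: Williamson ether synthesis; both phenoxides are alkylated, and the warm conditions are needed for the hydroxyl that is hydrogen-bonded to the aldehyde.

Step 3
Reactants: 4 2,4-bis(benzyloxy)-5,6-dimethylbenzaldehyde
Product: 5 2,4-bis(benzyloxy)-5,6-dimethylbenzoic acid
Conditions: NaClO2, NaH2PO4, 2-methylbut-2-ene, t-BuOH/H2O, rt
Reagents that add atoms: sodium chlorite NaClO2, [Na+].[O-]Cl=O
Why: Pinnick oxidation; chlorous acid oxidises even a doubly ortho-substituted aldehyde and leaves benzyl ethers alone, and the alkene removes HOCl before it can chlorinate the electron-rich ring.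

Step 4
Reactants: 5 2,4-bis(benzyloxy)-5,6-dimethylbenzoic acid
Product: 6 prop-2-en-1-yl 2,4-bis(benzyloxy)-5,6-dimethylbenzoate
Conditions: allyl bromide, K2CO3, DMF, rt
Reagents that add atoms: allyl bromide, C=CCBr
Why: SN2 alkylation of the carboxylate; the ester forms without attack at the hindered carbonyl carbon, so the two ortho substituents do not matter.

Step 5
Reactants: 6 prop-2-en-1-yl 2,4-bis(benzyloxy)-5,6-dimethylbenzoate
Product: 8 2-oxoethyl 2,4-bis(benzyloxy)-5,6-dimethylbenzoate, via diol 7 (not isolated)
Conditions: K2OsO4·2H2O (cat.), NaIO4, 2,6-lutidine, dioxane/H2O, rt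
Reagents that add atoms: osmium tetroxide OsO4 (formed from K2OsO4·2H2O, carries the oxygen), O=[Os](=O)(=O)=O; sodium periodate NaIO4 (terminal oxidant), [Na+].[O-]I(=O)(=O)=O
Why: Lemieux–Johnson oxidation; catalytic dihydroxylation gives diol 7, which periodate cleaves to the aldehyde. The electron-rich arene and the benzyl ethers, which ozone might attack, are inert here, and 8 is used promptly because α-acyloxy aldehydes hydrate and oligomerise on standing.

Step 6
Reactants: 9 (2R)-but-3-yn-2-ol
Product: 10 (2R)-but-3-yn-2-yl methanesulfonate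
Conditions: MsCl, Et3N, CH2Cl2, −78 → 0 °C
Reagents that add atoms: methanesulfonyl chloride, CS(=O)(=O)Cl
Why: O-sulfonylation of a secondary alcohol; the C–O bond is not broken, so the (R) configuration is retained.

Step 7
Reactants: 8 2-oxoethyl 2,4-bis(benzyloxy)-5,6-dimethylbenzoate; 10 (2R)-but-3-yn-2-yl methanesulfonate
Product: 12 (2S,3S)-2-hydroxy-3-methylpent-4-yn-1-yl 2,4-bis(benzyloxy)-5,6-dimethylbenzoate, via allenylzinc 11 (not isolated)
Conditions: 10 (1.5 equiv), Pd(OAc)2 (5 mol%), PPh3 (5 mol%), Et2Zn (3 equiv), THF, −78 → −20 °C; aq. NH4Cl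
Reagents that add atoms: none
Why: Marshall propargylation; zerovalent palladium formed in the flask displaces the mesylate in an anti SN2′ sense, transmetalation gives the (P)-allenylzinc 11, and 11 adds to 8 through a cyclic SE2′ transition state. C4 is set by the mesylate with net inversion (R to S), and the C3 hydroxyl comes out anti to the methyl because the aldehyde substituent avoids the allenyl methyl in that transition state. The doubly ortho-substituted ester should resist both Et2Zn and acyl migration to the new zinc alkoxide.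

Step 8
Reactants: 12 (2S,3S)-2-hydroxy-3-methylpent-4-yn-1-yl 2,4-bis(benzyloxy)-5,6-dimethylbenzoate
Product: 13 (2S,3S)-2-[(tert-butyldimethylsilyl)oxy]-3-methylpent-4-yn-1-yl 2,4-bis(benzyloxy)-5,6-dimethylbenzoate
Conditions: TBSOTf, 2,6-lutidine, CH2Cl2, −78 → 0 °C
Reagents that add atoms: tert-butyldimethylsilyl trifluoromethanesulfonate, CC(C)(C)[Si](C)(C)OS(=O)(=O)C(F)(F)F
Why: silylation of a hindered secondary alcohol with the silyl triflate; the ether blocks acyl migration and keeps C3 at the alcohol level, so that C4 has no carbonyl neighbour until ring A exists.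

Step 9
Reactants: 13 (2S,3S)-2-[(tert-butyldimethylsilyl)oxy]-3-methylpent-4-yn-1-yl 2,4-bis(benzyloxy)-5,6-dimethylbenzoate
Product: 15 tert-butyl (4S,5S)-6-{[2,4-bis(benzyloxy)-5,6-dimethylbenzoyl]oxy}-5-[(tert-butyldimethylsilyl)oxy]-4-methylhex-2-ynoate, via lithium acetylide 14 (not isolated)
Conditions: LiN(SiMe3)2, THF, −78 °C; Boc2O, −78 → −20 °C; aq. NH4Cl
Reagents that add atoms: di-tert-butyl dicarbonate, CC(C)(C)OC(=O)OC(=O)OC(C)(C)C
Why: deprotonation of the terminal alkyne and C-acylation of acetylide 14 with the dicarbonate. The silylamide base is chosen because it should neither add to the hindered aryl ester nor metalate the ortho methyl of ring B, and the cold quench keeps the alkoxide by-product from isomerising the ynoate to the allenoate through C4–H.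

Step 10
Reactants: 16 methyl 3-oxopentanoate
Product: 18 methyl (2E)-3-methoxypent-2-enoate, via dimethyl ketal 17 (not isolated)
Conditions: HC(OMe)3, H2SO4 (cat.), MeOH, rt; then distillation
Reagents that add atoms: trimethyl orthoformate, COC(OC)OC
Why: acid-catalysed ketalisation followed by loss of methanol from 17 on distillation, the standard O-methylation of a β-keto ester to its conjugated (E)-enol ether. Any β,γ-isomer would give the same dienolate in step 11.

Step 11
Reactants: 18 methyl (2E)-3-methoxypent-2-enoate
Product: 20 (1Z,3Z)-1,3-dimethoxy-1-(trimethylsilyloxy)penta-1,3-diene, via lithium dienolate 19 (not isolated)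
Conditions: LiN(iPr)2, THF, −78 °C; Me3SiCl, −78 °C → rt; hexane, filtration, used crude
Reagents that add atoms: chlorotrimethylsilane, C[Si](C)(C)Cl
Why: γ-deprotonation of the vinylogous ester gives the extended enolate 19, which is silylated on oxygen (Brassard-type diene synthesis). The terminal methyl should lie cis to the C3 methoxy group, that is on the outside of the s-cis diene; the geometry at C1 has no consequence for the aromatised product.

Step 12
Reactants: 15 tert-butyl (4S,5S)-6-{[2,4-bis(benzyloxy)-5,6-dimethylbenzoyl]oxy}-5-[(tert-butyldimethylsilyl)oxy]-4-methylhex-2-ynoate; 20 (1Z,3Z)-1,3-dimethoxy-1-(trimethylsilyloxy)penta-1,3-diene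
Product: 23 tert-butyl 2-[(2S,3S)-4-{[2,4-bis(benzyloxy)-5,6-dimethylbenzoyl]oxy}-3-[(tert-butyldimethylsilyl)oxy]butan-2-yl]-6-hydroxy-4-methoxy-3-methylbenzoate, via cycloadduct 21 (not isolated), via aryl silyl ether 22 (not isolated)
Conditions: 20 (4 equiv), toluene (1 M), 120 °C, sealed tube; then 0.5 M HCl, THF, 0 °C
Reagents that add atoms: none
Why: The electron-rich 1,1,3-trioxygenated diene 20 adds to ynoate 15 in a normal-demand Diels–Alder reaction that is concerted but asynchronous; its stepwise limit, vinylogous Michael addition followed by ring closure, would form the same bonds. The largest HOMO coefficient of 20 is at the methyl-bearing terminus (future C5) and the largest LUMO coefficient of 15 is at the β-carbon C4a, so C5–C4a forms ahead of C8–C8a; this pairing fixes the one regiochemistry needed and puts the carboxyl between the C8 oxygen and the side chain. Ring A is closed as a six-membered carbocycle by this intermolecular [4+2] mode, and adduct 21 is a cyclohexa-1,4-diene whose C8 ketal loses methanol by 1,4-elimination to give aryl silyl ether 22. Dilute acid then frees the phenol, so the diene methoxy becomes the C6 methyl ether and the silyloxy group the C8 hydroxyl, without any selective alkylation. The closest known reaction type is the addition of Brassard- and Danishefsky-type dienes to acetylenic esters with aromatisation to salicylates and resorcylates. No stereocentre is created, since the two sp3 ring carbons of 21 disappear on aromatisation, and C4 is propargylic and not enolisable under neutral thermal conditions, so its (S) configuration should be carried through. No Lewis acid is used, so the silyl ether and the tert-butyl ester are safe, and the excess of 20 and the high concentration offset its loss by silyl transfer or oligomerisation. The main hazard is steric: the bond C5–C4a joins a methyl-bearing diene terminus to an alkyne carbon that carries a branched chain.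

Step 13
Reactants: 23 tert-butyl 2-[(2S,3S)-4-{[2,4-bis(benzyloxy)-5,6-dimethylbenzoyl]oxy}-3-[(tert-butyldimethylsilyl)oxy]butan-2-yl]-6-hydroxy-4-methoxy-3-methylbenzoate
Product: 24 tert-butyl 2-[(2S,3S)-4-{[2,4-bis(benzyloxy)-5,6-dimethylbenzoyl]oxy}-3-hydroxybutan-2-yl]-6-hydroxy-4-methoxy-3-methylbenzoate
Conditions: HF·pyridine, pyridine, THF, 0 °C → rt
Reagents that add atoms: none
Why: fluoride-mediated desilylation under buffered, weakly acidic conditions; no alkoxide is formed, so the ring B acyl group should not migrate from O9 to O3, and the tert-butyl ester is too hindered to lactonise with the new hydroxyl.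

Step 14
Reactants: 24 tert-butyl 2-[(2S,3S)-4-{[2,4-bis(benzyloxy)-5,6-dimethylbenzoyl]oxy}-3-hydroxybutan-2-yl]-6-hydroxy-4-methoxy-3-methylbenzoate
Product: 25 tert-butyl 2-[(2S)-4-{[2,4-bis(benzyloxy)-5,6-dimethylbenzoyl]oxy}-3-oxobutan-2-yl]-6-hydroxy-4-methoxy-3-methylbenzoate
Conditions: Dess–Martin periodinane, NaHCO3, CH2Cl2, 0 °C → rt
Reagents that add atoms: none
Why: Dess–Martin oxidation of a secondary alcohol under buffered, near-neutral conditions, which a hydrogen-bonded salicylate phenol normally tolerates. C4 is now α to a ketone, but enolisation towards it is disfavoured because the doubly ortho-substituted aryl ring cannot become coplanar with the enol; 25 is used at once.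

Step 15
Reactants: 25 tert-butyl 2-[(2S)-4-{[2,4-bis(benzyloxy)-5,6-dimethylbenzoyl]oxy}-3-oxobutan-2-yl]-6-hydroxy-4-methoxy-3-methylbenzoate
Product: 27 [(3R,4S)-3,8-dihydroxy-6-methoxy-4,5-dimethyl-1-oxo-3,4-dihydro-1H-isochromen-3-yl]methyl 2,4-bis(benzyloxy)-5,6-dimethylbenzoate, via keto acid 26 (not isolated)
Conditions: CF3CO2H/CH2Cl2 (1:4), 0 °C
Reagents that add atoms: none
Why: acidolysis of the tert-butyl ester (alkyl–oxygen cleavage) frees keto acid 26, whose carboxyl adds to the C3 ketone in a 6-exo closure. C3 is set under thermodynamic control: the hydroxyl takes the axial, anomerically favoured position trans to the C4 methyl, which the peri C5 methyl holds pseudoaxial. Short exposure at 0 °C limits enolisation and dehydration across C3–C4, and the open ring position C7 is flanked by two oxygen substituents, which should hinder tert-butylation.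

Step 16
Reactants: 27 [(3R,4S)-3,8-dihydroxy-6-methoxy-4,5-dimethyl-1-oxo-3,4-dihydro-1H-isochromen-3-yl]methyl 2,4-bis(benzyloxy)-5,6-dimethylbenzoate
Product: 28 [(3R,4S)-3,8-dihydroxy-6-methoxy-4,5-dimethyl-1-oxo-3,4-dihydro-1H-isochromen-3-yl]methyl 2,4-dihydroxy-5,6-dimethylbenzoate
Conditions: H2 (1 atm), Pd/C (10%), EtOAc, rt
Reagents that add atoms: none
Why: hydrogenolysis of the two aryl benzyl ethers; the conditions are neutral, and neither the lactol, the two esters nor the C4–H bond is cleaved by hydrogen over Pd/C under these conditions.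

## Compound list

1 | 4,5-dimethylbenzene-1,3-diol (4,5-dimethylresorcinol) | Oc1cc(O)c(C)c(C)c1 | starting material
2 | [(2,4-dihydroxy-5,6-dimethylphenyl)methylidene]dimethylammonium chloride | C[N+](C)=Cc1c(O)cc(O)c(C)c1C.[Cl-] | intermediate
3 | 2,4-dihydroxy-5,6-dimethylbenzaldehyde | O=Cc1c(O)cc(O)c(C)c1C | intermediate
4 | 2,4-bis(benzyloxy)-5,6-dimethylbenzaldehyde | O=Cc1c(OCc2ccccc2)cc(OCc2ccccc2)c(C)c1C | intermediate
5 | 2,4-bis(benzyloxy)-5,6-dimethylbenzoic acid | OC(=O)c1c(OCc2ccccc2)cc(OCc2ccccc2)c(C)c1C | intermediate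
6 | prop-2-en-1-yl 2,4-bis(benzyloxy)-5,6-dimethylbenzoate | C=CCOC(=O)c1c(OCc2ccccc2)cc(OCc2ccccc2)c(C)c1C | intermediate
7 | 2,3-dihydroxypropyl 2,4-bis(benzyloxy)-5,6-dimethylbenzoate (racemic) | OCC(O)COC(=O)c1c(OCc2ccccc2)cc(OCc2ccccc2)c(C)c1C | intermediate
8 | 2-oxoethyl 2,4-bis(benzyloxy)-5,6-dimethylbenzoate | O=CCOC(=O)c1c(OCc2ccccc2)cc(OCc2ccccc2)c(C)c1C | intermediate
9 | (2R)-but-3-yn-2-ol | C[C@@H](O)C#C | starting material
10 | (2R)-but-3-yn-2-yl methanesulfonate | C[C@@H](OS(C)(=O)=O)C#C | intermediate
11 | (P)-buta-1,2-dien-1-yl(ethyl)zinc | CC[Zn]C([H])=[C@@]=C([H])C | intermediate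
12 | (2S,3S)-2-hydroxy-3-methylpent-4-yn-1-yl 2,4-bis(benzyloxy)-5,6-dimethylbenzoate | C#C[C@H](C)[C@H](O)COC(=O)c1c(OCc2ccccc2)cc(OCc2ccccc2)c(C)c1C | intermediate
13 | (2S,3S)-2-[(tert-butyldimethylsilyl)oxy]-3-methylpent-4-yn-1-yl 2,4-bis(benzyloxy)-5,6-dimethylbenzoate | C#C[C@H](C)[C@H](O[Si](C)(C)C(C)(C)C)COC(=O)c1c(OCc2ccccc2)cc(OCc2ccccc2)c(C)c1C | intermediate
14 | [(3S,4S)-5-{[2,4-bis(benzyloxy)-5,6-dimethylbenzoyl]oxy}-4-[(tert-butyldimethylsilyl)oxy]-3-methylpent-1-yn-1-yl]lithium | [Li]C#C[C@H](C)[C@H](O[Si](C)(C)C(C)(C)C)COC(=O)c1c(OCc2ccccc2)cc(OCc2ccccc2)c(C)c1C | intermediate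
15 | tert-butyl (4S,5S)-6-{[2,4-bis(benzyloxy)-5,6-dimethylbenzoyl]oxy}-5-[(tert-butyldimethylsilyl)oxy]-4-methylhex-2-ynoate | CC(C)(C)OC(=O)C#C[C@H](C)[C@H](O[Si](C)(C)C(C)(C)C)COC(=O)c1c(OCc2ccccc2)cc(OCc2ccccc2)c(C)c1C | intermediate
16 | methyl 3-oxopentanoate | CCC(=O)CC(=O)OC | starting material
17 | methyl 3,3-dimethoxypentanoate | CCC(OC)(OC)CC(=O)OC | intermediate
18 | methyl (2E)-3-methoxypent-2-enoate | CC/C(OC)=C\C(=O)OC | intermediate
19 | lithium (1E,3Z)-1,3-dimethoxypenta-1,3-dien-1-olate | C/C=C(\OC)/C=C(/OC)O[Li] | intermediate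
20 | (1Z,3Z)-1,3-dimethoxy-1-(trimethylsilyloxy)penta-1,3-diene | C/C=C(\OC)/C=C(/OC)O[Si](C)(C)C | intermediate
21 | tert-butyl 2-[(2S,3S)-4-{[2,4-bis(benzyloxy)-5,6-dimethylbenzoyl]oxy}-3-[(tert-butyldimethylsilyl)oxy]butan-2-yl]-4,6-dimethoxy-3-methyl-6-(trimethylsilyloxy)cyclohexa-1,4-diene-1-carboxylate (mixture of isomers at ring C3 and C6) | COC1=CC(OC)(O[Si](C)(C)C)C(C(=O)OC(C)(C)C)=C(C1C)[C@H](C)[C@H](O[Si](C)(C)C(C)(C)C)COC(=O)c1c(OCc2ccccc2)cc(OCc2ccccc2)c(C)c1C | intermediate
22 | tert-butyl 2-[(2S,3S)-4-{[2,4-bis(benzyloxy)-5,6-dimethylbenzoyl]oxy}-3-[(tert-butyldimethylsilyl)oxy]butan-2-yl]-4-methoxy-3-methyl-6-(trimethylsilyloxy)benzoate | COc1cc(O[Si](C)(C)C)c(C(=O)OC(C)(C)C)c(c1C)[C@H](C)[C@H](O[Si](C)(C)C(C)(C)C)COC(=O)c1c(OCc2ccccc2)cc(OCc2ccccc2)c(C)c1C | intermediate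
23 | tert-butyl 2-[(2S,3S)-4-{[2,4-bis(benzyloxy)-5,6-dimethylbenzoyl]oxy}-3-[(tert-butyldimethylsilyl)oxy]butan-2-yl]-6-hydroxy-4-methoxy-3-methylbenzoate | COc1cc(O)c(C(=O)OC(C)(C)C)c(c1C)[C@H](C)[C@H](O[Si](C)(C)C(C)(C)C)COC(=O)c1c(OCc2ccccc2)cc(OCc2ccccc2)c(C)c1C | intermediate
24 | tert-butyl 2-[(2S,3S)-4-{[2,4-bis(benzyloxy)-5,6-dimethylbenzoyl]oxy}-3-hydroxybutan-2-yl]-6-hydroxy-4-methoxy-3-methylbenzoate | COc1cc(O)c(C(=O)OC(C)(C)C)c(c1C)[C@H](C)[C@H](O)COC(=O)c1c(OCc2ccccc2)cc(OCc2ccccc2)c(C)c1C | intermediate
25 | tert-butyl 2-[(2S)-4-{[2,4-bis(benzyloxy)-5,6-dimethylbenzoyl]oxy}-3-oxobutan-2-yl]-6-hydroxy-4-methoxy-3-methylbenzoate | COc1cc(O)c(C(=O)OC(C)(C)C)c(c1C)[C@H](C)C(=O)COC(=O)c1c(OCc2ccccc2)cc(OCc2ccccc2)c(C)c1C | intermediate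
26 | 2-[(2S)-4-{[2,4-bis(benzyloxy)-5,6-dimethylbenzoyl]oxy}-3-oxobutan-2-yl]-6-hydroxy-4-methoxy-3-methylbenzoic acid | COc1cc(O)c(C(=O)O)c(c1C)[C@H](C)C(=O)COC(=O)c1c(OCc2ccccc2)cc(OCc2ccccc2)c(C)c1C | intermediate
27 | [(3R,4S)-3,8-dihydroxy-6-methoxy-4,5-dimethyl-1-oxo-3,4-dihydro-1H-isochromen-3-yl]methyl 2,4-bis(benzyloxy)-5,6-dimethylbenzoate | COc1cc(O)c2c(c1C)[C@H](C)[C@](O)(COC(=O)c1c(OCc3ccccc3)cc(OCc3ccccc3)c(C)c1C)OC2=O | intermediate
28 | [(3R,4S)-3,8-dihydroxy-6-methoxy-4,5-dimethyl-1-oxo-3,4-dihydro-1H-isochromen-3-yl]methyl 2,4-dihydroxy-5,6-dimethylbenzoate | COc1cc(O)c2c(c1C)[C@H](C)[C@](O)(COC(=O)c1c(O)cc(O)c(C)c1C)OC2=O | target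

## Step count and least certain steps

Total: 16 steps. Longest linear sequence: 13 steps (steps 1–5, 7–9, 12–16).

**Step 12 (key step).** The cycloaddition is most likely to be too slow. The forming C5–C4a bond joins a methyl-bearing diene terminus to an alkyne carbon with a branched substituent, so hydrolysis, silyl transfer or oligomerisation of 20 may use up the diene before 15 reacts. Prolonged heating could then isomerise the ynoate to the allenoate and erode C4. The fallback changes the activating group of the dienophile. From 13, deprotonation with LiN(SiMe3)2 and formylation with DMF should give (2S,3S)-2-[(tert-butyldimethylsilyl)oxy]-3-methyl-6-oxohex-4-yn-1-yl 2,4-bis(benzyloxy)-5,6-dimethylbenzoate F1. An ynal is a far more electrophilic and less hindered dienophile than the tert-butyl ynoate, so 20 should add at lower temperature with the same regiochemistry. After loss of methanol and hydrolysis of the aryl silyl ether this would give (2S,3S)-2-[(tert-butyldimethylsilyl)oxy]-3-(2-formyl-3-hydroxy-5-methoxy-6-methylphenyl)butyl 2,4-bis(benzyloxy)-5,6-dimethylbenzoate F2. Pinnick oxidation (NaClO2, NaH2PO4, large excess of 2-methylbut-2-ene) would give 2-[(2S,3S)-4-{[2,4-bis(benzyloxy)-5,6-dimethylbenzoyl]oxy}-3-[(tert-butyldimethylsilyl)oxy]butan-2-yl]-6-hydroxy-4-methoxy-3-methylbenzoic acid F3. Esterification of the acid with tert-butyl 2,2,2-trichloroacetimidate returns to the route at 23.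

**Step 9.** The base may metalate the ortho methyl of ring B or attack an ester instead of cleanly forming the acetylide, deprotonation may be incomplete, or the alkoxide released from the dicarbonate may isomerise the product through C4–H. The fallback avoids lithium bases. From 13, carboxylation with CO2 (1 atm), AgI (cat.) and Cs2CO3 in DMF should give (4S,5S)-6-{[2,4-bis(benzyloxy)-5,6-dimethylbenzoyl]oxy}-5-[(tert-butyldimethylsilyl)oxy]-4-methylhex-2-ynoic acid F4. This acid is strong enough to be esterified by tert-butyl 2,2,2-trichloroacetimidate without added catalyst, which comes back to the route at 15.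

**Step 7.** Selectivity may be poor: the allenylzinc can lose configuration before it adds, ethyl transfer from Et2Zn to the aldehyde can compete, and the α-acyloxy aldehyde 8 can hydrate or oligomerise, all of which lower the diastereomeric and enantiomeric purity of 12. The fallback changes the order in which the fragments are joined, so that the propargylation is run on a standard α-alkoxy aldehyde. From 10 and purchased (4-methoxybenzyloxy)acetaldehyde, the same Pd(OAc)2/PPh3/Et2Zn conditions should give (2S,3S)-1-[(4-methoxybenzyl)oxy]-3-methylpent-4-yn-2-ol F5. Silylation (TBSOTf, 2,6-lutidine) gives tert-butyl{[(2S,3S)-1-[(4-methoxybenzyl)oxy]-3-methylpent-4-yn-2-yl]oxy}dimethylsilane F6. Oxidative removal of the 4-methoxybenzyl group with DDQ gives (2S,3S)-2-[(tert-butyldimethylsilyl)oxy]-3-methylpent-4-yn-1-ol F7. Mitsunobu esterification of F7 with acid 5 (PPh3, diisopropyl azodicarboxylate), in which the hindered carboxylate acts as the nucleophile, returns to the route at 13.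

**Step 15.** In trifluoroacetic acid the open keto acid 26 may enolise towards C4 and lose enantiomeric purity, the lactol may dehydrate across C3–C4 to the isocoumarin, and the tert-butyl cation may alkylate the electron-rich rings. The fallback carries the carboxyl as a benzyl ester, so that no acid step is needed. From 13, LiN(SiMe3)2 and benzyl chloroformate should give benzyl (4S,5S)-6-{[2,4-bis(benzyloxy)-5,6-dimethylbenzoyl]oxy}-5-[(tert-butyldimethylsilyl)oxy]-4-methylhex-2-ynoate F8. Cycloaddition with 20 as in step 12 gives benzyl 2-[(2S,3S)-4-{[2,4-bis(benzyloxy)-5,6-dimethylbenzoyl]oxy}-3-[(tert-butyldimethylsilyl)oxy]butan-2-yl]-6-hydroxy-4-methoxy-3-methylbenzoate F9. HF·pyridine gives benzyl 2-[(2S,3S)-4-{[2,4-bis(benzyloxy)-5,6-dimethylbenzoyl]oxy}-3-hydroxybutan-2-yl]-6-hydroxy-4-methoxy-3-methylbenzoate F10. F10 is oxidised at once, because its primary-alkyl ester is more prone to lactonise with the C3 hydroxyl than the tert-butyl ester of 24. Dess–Martin oxidation gives benzyl 2-[(2S)-4-{[2,4-bis(benzyloxy)-5,6-dimethylbenzoyl]oxy}-3-oxobutan-2-yl]-6-hydroxy-4-methoxy-3-methylbenzoate F11. Hydrogenolysis over Pd/C then removes all three benzyl groups, and 2-[(2S)-4-[(2,4-dihydroxy-5,6-dimethylbenzoyl)oxy]-3-oxobutan-2-yl]-6-hydroxy-4-methoxy-3-methylbenzoic acid F12 closes under neutral conditions to the target 28.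

## Further compounds

F1 | step 12 | (2S,3S)-2-[(tert-butyldimethylsilyl)oxy]-3-methyl-6-oxohex-4-yn-1-yl 2,4-bis(benzyloxy)-5,6-dimethylbenzoate | O=CC#C[C@H](C)[C@H](O[Si](C)(C)C(C)(C)C)COC(=O)c1c(OCc2ccccc2)cc(OCc2ccccc2)c(C)c1C
F2 | step 12 | (2S,3S)-2-[(tert-butyldimethylsilyl)oxy]-3-(2-formyl-3-hydroxy-5-methoxy-6-methylphenyl)butyl 2,4-bis(benzyloxy)-5,6-dimethylbenzoate | COc1cc(O)c(C=O)c(c1C)[C@H](C)[C@H](O[Si](C)(C)C(C)(C)C)COC(=O)c1c(OCc2ccccc2)cc(OCc2ccccc2)c(C)c1C
F3 | step 12 | 2-[(2S,3S)-4-{[2,4-bis(benzyloxy)-5,6-dimethylbenzoyl]oxy}-3-[(tert-butyldimethylsilyl)oxy]butan-2-yl]-6-hydroxy-4-methoxy-3-methylbenzoic acid | COc1cc(O)c(C(=O)O)c(c1C)[C@H](C)[C@H](O[Si](C)(C)C(C)(C)C)COC(=O)c1c(OCc2ccccc2)cc(OCc2ccccc2)c(C)c1C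
F4 | step 9 | (4S,5S)-6-{[2,4-bis(benzyloxy)-5,6-dimethylbenzoyl]oxy}-5-[(tert-butyldimethylsilyl)oxy]-4-methylhex-2-ynoic acid | OC(=O)C#C[C@H](C)[C@H](O[Si](C)(C)C(C)(C)C)COC(=O)c1c(OCc2ccccc2)cc(OCc2ccccc2)c(C)c1C
F5 | step 7 | (2S,3S)-1-[(4-methoxybenzyl)oxy]-3-methylpent-4-yn-2-ol | C#C[C@H](C)[C@H](O)COCc1ccc(OC)cc1
F6 | step 7 | tert-butyl{[(2S,3S)-1-[(4-methoxybenzyl)oxy]-3-methylpent-4-yn-2-yl]oxy}dimethylsilane | C#C[C@H](C)[C@H](O[Si](C)(C)C(C)(C)C)COCc1ccc(OC)cc1
F7 | step 7 | (2S,3S)-2-[(tert-butyldimethylsilyl)oxy]-3-methylpent-4-yn-1-ol | C#C[C@H](C)[C@H](O[Si](C)(C)C(C)(C)C)CO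
F8 | step 15 | benzyl (4S,5S)-6-{[2,4-bis(benzyloxy)-5,6-dimethylbenzoyl]oxy}-5-[(tert-butyldimethylsilyl)oxy]-4-methylhex-2-ynoate | O=C(OCc1ccccc1)C#C[C@H](C)[C@H](O[Si](C)(C)C(C)(C)C)COC(=O)c1c(OCc2ccccc2)cc(OCc2ccccc2)c(C)c1C
F9 | step 15 | benzyl 2-[(2S,3S)-4-{[2,4-bis(benzyloxy)-5,6-dimethylbenzoyl]oxy}-3-[(tert-butyldimethylsilyl)oxy]butan-2-yl]-6-hydroxy-4-methoxy-3-methylbenzoate | COc1cc(O)c(C(=O)OCc2ccccc2)c(c1C)[C@H](C)[C@H](O[Si](C)(C)C(C)(C)C)COC(=O)c1c(OCc2ccccc2)cc(OCc2ccccc2)c(C)c1C
F10 | step 15 | benzyl 2-[(2S,3S)-4-{[2,4-bis(benzyloxy)-5,6-dimethylbenzoyl]oxy}-3-hydroxybutan-2-yl]-6-hydroxy-4-methoxy-3-methylbenzoate | COc1cc(O)c(C(=O)OCc2ccccc2)c(c1C)[C@H](C)[C@H](O)COC(=O)c1c(OCc2ccccc2)cc(OCc2ccccc2)c(C)c1C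
F11 | step 15 | benzyl 2-[(2S)-4-{[2,4-bis(benzyloxy)-5,6-dimethylbenzoyl]oxy}-3-oxobutan-2-yl]-6-hydroxy-4-methoxy-3-methylbenzoate | COc1cc(O)c(C(=O)OCc2ccccc2)c(c1C)[C@H](C)C(=O)COC(=O)c1c(OCc2ccccc2)cc(OCc2ccccc2)c(C)c1C
F12 | step 15 | 2-[(2S)-4-[(2,4-dihydroxy-5,6-dimethylbenzoyl)oxy]-3-oxobutan-2-yl]-6-hydroxy-4-methoxy-3-methylbenzoic acid | COc1cc(O)c(C(=O)O)c(c1C)[C@H](C)C(=O)COC(=O)c1c(O)cc(O)c(C)c1C
A1 | alternative 1 | benzyl 2-(benzyloxy)-6-[(2S)-3-(hydroxymethyl)but-3-en-2-yl]-4-methoxy-5-methylbenzoate | COc1cc(OCc2ccccc2)c(C(=O)OCc2ccccc2)c(c1C)[C@H](C)C(=C)CO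
A2 | alternative 1 | 2,2-dimethyl-6-(3-methyl-2,4-dioxopentyl)-4H-1,3-dioxin-4-one | CC(=O)C(C)C(=O)CC1=CC(=O)OC(C)(C)O1
A3 | alternative 1 | benzyl 2-(benzyloxy)-6-[(2S)-3-{[(2,4-dihydroxy-5,6-dimethylbenzoyl)oxy]methyl}but-3-en-2-yl]-4-methoxy-5-methylbenzoate | COc1cc(OCc2ccccc2)c(C(=O)OCc2ccccc2)c(c1C)[C@H](C)C(=C)COC(=O)c1c(O)cc(O)c(C)c1C
A4 | alternative 2 | [(3S)-7-(benzyloxy)-2-hydroxy-5-methoxy-3,4-dimethyl-1-oxo-2,3-dihydro-1H-inden-2-yl]methyl 2,4-bis(benzyloxy)-5,6-dimethylbenzoate (either configuration at C2) | COc1cc(OCc3ccccc3)c2c(c1C)[C@H](C)C(O)(COC(=O)c1c(OCc3ccccc3)cc(OCc3ccccc3)c(C)c1C)C2=O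
A5 | alternative 2 | [(3R,4S)-8-(benzyloxy)-3-hydroxy-6-methoxy-4,5-dimethyl-1-oxo-3,4-dihydro-1H-isochromen-3-yl]methyl 2,4-bis(benzyloxy)-5,6-dimethylbenzoate | COc1cc(OCc3ccccc3)c2c(c1C)[C@H](C)[C@](O)(COC(=O)c1c(OCc3ccccc3)cc(OCc3ccccc3)c(C)c1C)OC2=O
A6 | alternative 3 | (2R,3R)-2-[(tert-butyldimethylsilyl)oxy]-7-(2,2-dimethyl-4-oxo-4H-1,3-dioxin-6-yl)-3,5-dimethyl-4,6-dioxoheptyl 2,4-bis(benzyloxy)-5,6-dimethylbenzoate (either configuration at C5) | CC1(C)OC(=O)C=C(CC(=O)C(C)C(=O)[C@H](C)[C@@H](O[Si](C)(C)C(C)(C)C)COC(=O)c2c(OCc3ccccc3)cc(OCc3ccccc3)c(C)c2C)O1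
A7 | alternative 3 | (2R,3S)-2-[(tert-butyldimethylsilyl)oxy]-3-(7-hydroxy-2,2,6-trimethyl-4-oxo-4H-1,3-benzodioxin-5-yl)butyl 2,4-bis(benzyloxy)-5,6-dimethylbenzoate | CC1(C)OC(=O)c2c(O1)cc(O)c(C)c2[C@H](C)[C@@H](O[Si](C)(C)C(C)(C)C)COC(=O)c1c(OCc3ccccc3)cc(OCc3ccccc3)c(C)c1C
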